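**Plan**

1. Retrosynthesis: the aryl O–Si bond is cut last; the isopropyl group on the carbinol carbon is then traced back (isopropenyl ⇐ acetyl ⇐ 1-hydroxyethyl) to a formyl group.
2. The resulting 1-aroyloxy-4-methylcyclohex-3-ene-1-carbaldehyde is cut at the two ring C–C bonds that flank the unit CH2–C(CH3)=CH–CH2. That unit is isoprene; the other two ring atoms (the O-bearing quaternary carbon and its CH2 neighbour on the saturated side) are the C=C of an α-(aroyloxy)acrolein.
3. Enabling feature: in the cyclohexene ring the methyl-bearing alkene carbon is 1,4 to the oxygenated quaternary carbon (the "para" pattern of an isoprene cycloadduct), and the carbon attached to that quaternary carbon can be raised to the aldehyde level. The target's own ester then becomes the α-substituent of a captodative dienophile.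
4. Forward: the aryl acid is made by double Stille prenylation, hydrolysis and O-silylation. Enol esterification of 2,2-dimethyl-1,3-dioxan-5-one and a retro-hetero-Diels–Alder reaction give the acrolein. The cyclohexene ring is closed in one intermolecular [4+2] step, CHO is converted to isopropyl in four steps, and the phenol is desilylated.
5. Stereochemistry: the only stereocentre (the quaternary C–O carbon, R) arises in the cycloaddition under a chiral primary ammonium catalyst (face selectivity combined with "para" regioselectivity). No later step breaks a bond at this carbon.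

Key step: step 6

Remarks: compounds 1, 2, 7 and 12 are taken as commercial. The catalyst antipode that leads to the (R) adduct is not assigned in advance, and the choice is to be confirmed on the adduct. Numbered building blocks stand under "Reactants"; "Reagents that add atoms" lists un-numbered reagents only. Ar′CO2 = 4-[(tert-butyldimethylsilyl)oxy]-3,5-bis(3-methylbut-2-en-1-yl)benzoate.

**Route**

Step 1
Reactants: 1 methyl 3,5-dibromo-4-hydroxybenzoate; 2 tributyl(3-methylbut-2-en-1-yl)stannane (2.4 equiv)
Product: 3 methyl 4-hydroxy-3,5-bis(3-methylbut-2-en-1-yl)benzoate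
Conditions: Pd(PPh3)4 (10 mol %), DMF, 100 °C
Reagents that add atoms: none
Why: Double Stille coupling; the allyl-type stannane should transfer the prenyl group through its unsubstituted CH2 terminus to give the linear prenyl arene, and the neutral conditions tolerate the ester and the free phenol.

Step 2
Reactants: 3 methyl 4-hydroxy-3,5-bis(3-methylbut-2-en-1-yl)benzoate
Product: 4 4-hydroxy-3,5-bis(3-methylbut-2-en-1-yl)benzoic acid
Conditions: LiOH, THF/MeOH/H2O, 50 °C; then 1 M HCl to pH 3, 0 °C
Reagents that add atoms: lithium hydroxide, [Li+].[OH-]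
Why: Saponification of a methyl benzoate; the alkenes are inert to aqueous base, and cold, brief acidification should avoid acid-catalysed chroman formation from the ortho-prenyl phenol.

Step 3
Reactants: 4 4-hydroxy-3,5-bis(3-methylbut-2-en-1-yl)benzoic acid
Product: 6 4-[(tert-butyldimethylsilyl)oxy]-3,5-bis(3-methylbut-2-en-1-yl)benzoic acid, via bis-silylated silyl ester 5 (not isolated)
Conditions: TBSCl (2.5 equiv), imidazole, DMF, 40 °C; then AcOH/THF/H2O, rt
Reagents that add atoms: tert-butyldimethylsilyl chloride, CC(C)(C)[Si](C)(C)Cl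
Why: Silylation of both OH groups followed by selective hydrolysis of the far more labile silyl ester should leave the hindered aryl silyl ether in place (silyl ether protection).

Step 4
Reactants: 6 4-[(tert-butyldimethylsilyl)oxy]-3,5-bis(3-methylbut-2-en-1-yl)benzoic acid; 7 2,2-dimethyl-1,3-dioxan-5-one
Product: 10 2,2-dimethyl-4H-1,3-dioxin-5-yl Ar′CO2 ester, via acid chloride 8 (not isolated), via potassium enolate 9 (not isolated)
Conditions: (a) 6, 1-chloro-N,N,2-trimethylprop-1-en-1-amine, CH2Cl2, 0 °C → rt; (b) 7, KHMDS, THF, −78 °C; then 8, −78 → 0 °C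
Reagents that add atoms: none
Why: The α-chloroenamine makes the acid chloride without HCl, so the prenyl alkenes are not hydrochlorinated, and the potassium enolate should be acylated on oxygen by the hard acyl chloride (enolate O-acylation to an enol ester).

Step 5
Reactants: 10 2,2-dimethyl-4H-1,3-dioxin-5-yl Ar′CO2 ester
Product: 11 3-oxoprop-1-en-2-yl Ar′CO2 ester (α-(aroyloxy)acrolein)
Conditions: toluene, 110 °C, BHT (cat.), slow N2 sweep
Reagents that add atoms: none
Why: Retro-hetero-Diels–Alder reaction of the 4H-1,3-dioxin expels acetone and unveils the 2-acyloxyacrolein; removal of acetone drives the cycloreversion.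

Step 6
Reactants: 11 3-oxoprop-1-en-2-yl Ar′CO2 ester; 12 isoprene
Product: 13 (1R)-1-formyl-4-methylcyclohex-3-en-1-yl Ar′CO2 ester
Conditions: chiral triamine N1-[4-methyl-1-(pyrrolidin-1-yl)pentan-2-yl]-3-phenylpropane-1,2-diamine (10 mol %; "like" diastereomer, the enantiomer that gives the (R) adduct), C6F5SO3H (27.5 mol %), EtNO2, rt, diene in excess
Reagents that add atoms: none
Why: The primary amine of the catalyst condenses with the formyl group of 11 to an α-acyloxy aldiminium ion of lowered LUMO, to which isoprene adds in a concerted, asynchronous, suprafacial [4+2] cycloaddition; the closest known reaction type is the primary-ammonium-catalysed Diels–Alder reaction of α-(acyloxy)acroleins with 1,3-dienes, here run with the target's own para-oxygenated aroyl group as the acyloxy group. The cyclohexene ring closes in an intermolecular six-membered pericyclic transition state in which both new C–C bonds form together, so no ring-closure constraint has to be overcome. The only new stereocentre, the quaternary carbon bearing oxygen, is controlled by the catalyst: hydrogen bonding of the ester C=O to a neighbouring ammonium N–H should fix the iminium conformation and the benzyl side chain should shield one face, so that isoprene attacks the open face, and the catalyst antipode is chosen to give (R). Because the two ring arms at this carbon differ only in the position of the methyl-bearing alkene, the step needs face selectivity and regioselectivity together; the larger HOMO coefficient at C1 of isoprene should pair with the β-CH2 of the iminium ion to give the 1,4 ("para") adduct. The trisubstituted prenyl alkenes are not dienes and should not compete, and the aryl silyl ether should tolerate the ammonium salt, in which all acid is bound. The step is a pure 1:1 addition in which every atom of 11 and of one molecule of 12 is kept in 13, and hydrolysis of the product iminium ion returns the catalyst unchanged.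

Step 7
Reactants: 13 (1R)-1-formyl-4-methylcyclohex-3-en-1-yl Ar′CO2 ester
Product: 14 (1R)-1-(1-hydroxyethyl)-4-methylcyclohex-3-en-1-yl Ar′CO2 ester (both carbinol epimers)
Conditions: MeMgBr (1.1 equiv), THF/CH2Cl2, −78 °C; AcOH quench at −78 °C
Reagents that add atoms: methylmagnesium bromide, C[Mg]Br
Why: Grignard addition to the non-enolisable aldehyde should be much faster than attack on the aryl ester at −78 °C; the new carbinol centre is oxidised in the next step, and the cold acidic quench is meant to prevent 1,2-acyl migration to the new alkoxide.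

Step 8
Reactants: 14 (1R)-1-(1-hydroxyethyl)-4-methylcyclohex-3-en-1-yl Ar′CO2 ester
Product: 15 (1R)-1-acetyl-4-methylcyclohex-3-en-1-yl Ar′CO2 ester
Conditions: DMP, CH2Cl2, 0 °C → rt
Reagents that add atoms: none
Why: Dess–Martin oxidation of the secondary alcohol under near-neutral conditions should leave the alkenes, the silyl ether and the position of the ester untouched.

Step 9
Reactants: 15 (1R)-1-acetyl-4-methylcyclohex-3-en-1-yl Ar′CO2 ester
Product: 16 (1R)-4-methyl-1-(prop-1-en-2-yl)cyclohex-3-en-1-yl Ar′CO2 ester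
Conditions: Zn, CH2Br2, TiCl4 (pre-formed reagent), THF/CH2Cl2, 0 °C → rt, short reaction time
Reagents that add atoms: dibromomethane, BrCBr
Why: Takai–Lombardo methylenation; the non-basic gem-dimetallic titanium reagent should methylenate the hindered ketone without enolising it (base would trigger intramolecular Claisen-type acyl transfer in an α-acyloxy ketone) and should leave the ester alone.

Step 10
Reactants: 16 (1R)-4-methyl-1-(prop-1-en-2-yl)cyclohex-3-en-1-yl Ar′CO2 ester
Product: 17 (1R)-4-methyl-1-(propan-2-yl)cyclohex-3-en-1-yl Ar′CO2 ester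
Conditions: H2 (1 atm), RhCl(PPh3)3 (10 mol %), benzene/EtOH, rt, stopped after 1 equiv H2
Reagents that add atoms: none
Why: Homogeneous hydrogenation with the rhodium(I) chloride phosphine catalyst reduces 1,1-disubstituted alkenes far faster than trisubstituted ones, so the ring alkene and both prenyl groups should survive; no stereocentre is formed.

Step 11
Reactants: 17 (1R)-4-methyl-1-(propan-2-yl)cyclohex-3-en-1-yl Ar′CO2 ester
Product: 18 (1R)-4-methyl-1-(propan-2-yl)cyclohex-3-en-1-yl 4-hydroxy-3,5-bis(3-methylbut-2-en-1-yl)benzoate (target)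
Conditions: TBAF (1.1 equiv), AcOH (1.2 equiv), THF, 0 °C
Reagents that add atoms: none
Why: Fluoride cleavage of the aryl silyl ether; the acetic acid buffer should keep the medium from attacking the hindered tertiary benzoate.

**Compound list**

1 | methyl 3,5-dibromo-4-hydroxybenzoate | COC(=O)c1cc(Br)c(O)c(Br)c1 | starting material
2 | tributyl(3-methylbut-2-en-1-yl)stannane | CCCC[Sn](CCCC)(CCCC)CC=C(C)C | starting material
3 | methyl 4-hydroxy-3,5-bis(3-methylbut-2-en-1-yl)benzoate | COC(=O)c1cc(CC=C(C)C)c(O)c(CC=C(C)C)c1 | intermediate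
4 | 4-hydroxy-3,5-bis(3-methylbut-2-en-1-yl)benzoic acid | CC(C)=CCc1cc(C(=O)O)cc(CC=C(C)C)c1O | intermediate
5 | tert-butyldimethylsilyl 4-[(tert-butyldimethylsilyl)oxy]-3,5-bis(3-methylbut-2-en-1-yl)benzoate | CC(C)=CCc1cc(C(=O)O[Si](C)(C)C(C)(C)C)cc(CC=C(C)C)c1O[Si](C)(C)C(C)(C)C | intermediate
6 | 4-[(tert-butyldimethylsilyl)oxy]-3,5-bis(3-methylbut-2-en-1-yl)benzoic acid | CC(C)=CCc1cc(C(=O)O)cc(CC=C(C)C)c1O[Si](C)(C)C(C)(C)C | intermediate
7 | 2,2-dimethyl-1,3-dioxan-5-one | CC1(C)OCC(=O)CO1 | starting material
8 | 4-[(tert-butyldimethylsilyl)oxy]-3,5-bis(3-methylbut-2-en-1-yl)benzoyl chloride | CC(C)=CCc1cc(C(Cl)=O)cc(CC=C(C)C)c1O[Si](C)(C)C(C)(C)C | intermediate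
9 | potassium 2,2-dimethyl-4H-1,3-dioxin-5-olate | CC1(C)OCC([O-])=CO1.[K+] | intermediate
10 | 2,2-dimethyl-4H-1,3-dioxin-5-yl 4-[(tert-butyldimethylsilyl)oxy]-3,5-bis(3-methylbut-2-en-1-yl)benzoate | CC(C)=CCc1cc(C(=O)OC2=COC(C)(C)OC2)cc(CC=C(C)C)c1O[Si](C)(C)C(C)(C)C | intermediate
11 | 3-oxoprop-1-en-2-yl 4-[(tert-butyldimethylsilyl)oxy]-3,5-bis(3-methylbut-2-en-1-yl)benzoate | CC(C)=CCc1cc(C(=O)OC(=C)C=O)cc(CC=C(C)C)c1O[Si](C)(C)C(C)(C)C | intermediate
12 | isoprene (2-methylbuta-1,3-diene) | C=CC(C)=C | starting material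
13 | (1R)-1-formyl-4-methylcyclohex-3-en-1-yl 4-[(tert-butyldimethylsilyl)oxy]-3,5-bis(3-methylbut-2-en-1-yl)benzoate | CC(C)=CCc1cc(C(=O)O[C@@]2(C=O)CC=C(C)CC2)cc(CC=C(C)C)c1O[Si](C)(C)C(C)(C)C | intermediate
14 | (1R)-1-(1-hydroxyethyl)-4-methylcyclohex-3-en-1-yl 4-[(tert-butyldimethylsilyl)oxy]-3,5-bis(3-methylbut-2-en-1-yl)benzoate, both carbinol epimers | CC(C)=CCc1cc(C(=O)O[C@@]2(C(C)O)CC=C(C)CC2)cc(CC=C(C)C)c1O[Si](C)(C)C(C)(C)C | intermediate
15 | (1R)-1-acetyl-4-methylcyclohex-3-en-1-yl 4-[(tert-butyldimethylsilyl)oxy]-3,5-bis(3-methylbut-2-en-1-yl)benzoate | CC(C)=CCc1cc(C(=O)O[C@@]2(C(C)=O)CC=C(C)CC2)cc(CC=C(C)C)c1O[Si](C)(C)C(C)(C)C | intermediate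
16 | (1R)-4-methyl-1-(prop-1-en-2-yl)cyclohex-3-en-1-yl 4-[(tert-butyldimethylsilyl)oxy]-3,5-bis(3-methylbut-2-en-1-yl)benzoate | CC(C)=CCc1cc(C(=O)O[C@@]2(C(C)=C)CC=C(C)CC2)cc(CC=C(C)C)c1O[Si](C)(C)C(C)(C)C | intermediate
17 | (1R)-4-methyl-1-(propan-2-yl)cyclohex-3-en-1-yl 4-[(tert-butyldimethylsilyl)oxy]-3,5-bis(3-methylbut-2-en-1-yl)benzoate | CC(C)=CCc1cc(C(=O)O[C@@]2(C(C)C)CC=C(C)CC2)cc(CC=C(C)C)c1O[Si](C)(C)C(C)(C)C | intermediate
18 | (1R)-4-methyl-1-(propan-2-yl)cyclohex-3-en-1-yl 4-hydroxy-3,5-bis(3-methylbut-2-en-1-yl)benzoate | CC(C)=CCc1cc(C(=O)O[C@@]2(C(C)C)CC=C(C)CC2)cc(CC=C(C)C)c1O | target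

**Summary**

Total step count: 11. Longest linear sequence: 11 steps (1 → 18); 2, 7 and 12 enter as purchased building blocks.

Steps most likely to fail:

1. Step 6 (key cycloaddition). The large silyloxy-diprenylbenzoyl group may erode the enantiofacial or the para/meta discrimination, or the acyloxyacrolein may polymerise before it is trapped. Fallback, from acid chloride 8 (made from 6 as in step 4) back to 15: 8 is added to butane-2,3-dione and Et3N in THF, which O-acylates the dione enol to the captodative 3-oxobut-1-en-2-yl Ar′CO2 ester F1. F1 and isoprene 12 with ZnCl2 or BF3·OEt2 in CH2Cl2 should give the "para" Diels–Alder adduct, racemic 1-acetyl-4-methylcyclohex-3-en-1-yl Ar′CO2 ester F2. Preparative chromatography on a chiral stationary phase then separates the enantiomers; the (R) enantiomer is 15, where the route is rejoined, bypassing steps 5–8.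

2. Step 7 (methyl addition). The aroyl group may migrate from the tertiary oxygen to the newly formed secondary alkoxide before the quench. Fallback, from 13 back to 15 without an alkoxide: 13 is homologated with trimethylsilyldiazomethane (MgBr2·OEt2, CH2Cl2/Et2O, 0 °C). A 1,2-hydride shift in the diazonium betaine should give (1R)-4-methyl-1-[(trimethylsilyl)acetyl]cyclohex-3-en-1-yl Ar′CO2 ester F3, which is protodesilylated with MeOH on silica gel to the methyl ketone 15.

3. Step 10 (selective hydrogenation). The isopropenyl group next to the quaternary carbon may be reduced too slowly, so that trisubstituted alkenes are reduced or isomerised on prolonged exposure. Fallback, from 16 back to 17, differentiating the alkenes by hydroboration instead: 9-BBN (THF, 0 °C → rt) should add only to the 1,1-disubstituted alkene to give the B-alkyl-9-borabicyclo[3.3.1]nonane F4. Oxidation (NaBO3·4H2O, THF/H2O) gives (1R)-1-(1-hydroxypropan-2-yl)-4-methylcyclohex-3-en-1-yl Ar′CO2 ester F5 (side-chain epimers, of no consequence). Appel iodination (I2, PPh3, imidazole, CH2Cl2) gives (1R)-1-(1-iodopropan-2-yl)-4-methylcyclohex-3-en-1-yl Ar′CO2 ester F6, and radical reduction (Bu3SnH, AIBN, benzene, 80 °C) gives 17.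

Further compounds
F1 | step 6 | 3-oxobut-1-en-2-yl 4-[(tert-butyldimethylsilyl)oxy]-3,5-bis(3-methylbut-2-en-1-yl)benzoate | CC(C)=CCc1cc(C(=O)OC(=C)C(C)=O)cc(CC=C(C)C)c1O[Si](C)(C)C(C)(C)C
F2 | step 6 | racemic 1-acetyl-4-methylcyclohex-3-en-1-yl 4-[(tert-butyldimethylsilyl)oxy]-3,5-bis(3-methylbut-2-en-1-yl)benzoate | CC(C)=CCc1cc(C(=O)OC2(C(C)=O)CC=C(C)CC2)cc(CC=C(C)C)c1O[Si](C)(C)C(C)(C)C
F3 | step 7 | (1R)-4-methyl-1-[(trimethylsilyl)acetyl]cyclohex-3-en-1-yl 4-[(tert-butyldimethylsilyl)oxy]-3,5-bis(3-methylbut-2-en-1-yl)benzoate | CC(C)=CCc1cc(C(=O)O[C@@]2(C(=O)C[Si](C)(C)C)CC=C(C)CC2)cc(CC=C(C)C)c1O[Si](C)(C)C(C)(C)C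
F4 | step 10 | (1R)-1-[1-(9-borabicyclo[3.3.1]nonan-9-yl)propan-2-yl]-4-methylcyclohex-3-en-1-yl 4-[(tert-butyldimethylsilyl)oxy]-3,5-bis(3-methylbut-2-en-1-yl)benzoate | CC(C)=CCc1cc(C(=O)O[C@@]2(C(C)CB3C4CCCC3CCC4)CC=C(C)CC2)cc(CC=C(C)C)c1O[Si](C)(C)C(C)(C)C
F5 | step 10 | (1R)-1-(1-hydroxypropan-2-yl)-4-methylcyclohex-3-en-1-yl 4-[(tert-butyldimethylsilyl)oxy]-3,5-bis(3-methylbut-2-en-1-yl)benzoate | CC(C)=CCc1cc(C(=O)O[C@@]2(C(C)CO)CC=C(C)CC2)cc(CC=C(C)C)c1O[Si](C)(C)C(C)(C)C
F6 | step 10 | (1R)-1-(1-iodopropan-2-yl)-4-methylcyclohex-3-en-1-yl 4-[(tert-butyldimethylsilyl)oxy]-3,5-bis(3-methylbut-2-en-1-yl)benzoate | CC(C)=CCc1cc(C(=O)O[C@@]2(C(C)CI)CC=C(C)CC2)cc(CC=C(C)C)c1O[Si](C)(C)C(C)(C)C
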